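Agrimol B is cut at the two aryl C–OCH3 bonds of wing rings A and C and at the aryl–acyl bond of ring B. On each wing the methoxy-bearing carbon lies ortho to the butanoyl C=O and next to the ring CH3; in a wing made from 4-methylresorcinol it holds the only ring hydrogen. A single ketone-directed ruthenium-catalysed C–H oxygenation should therefore install both missing oxygens, each set apart from the seven others as a free phenol. The precursor is the methylene-bridged trimer heptaacetate, ring B unacylated, assembled by quinone methide coupling onto a benzyl-ester-blocked phloroglucinol. O-Methylation, acetate removal and Friedel–Crafts acylation with the (S)-acid chloride complete the route.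

Key step: step 7

Remark: 2,4,6-trihydroxybenzoic acid is taken as its commercial monohydrate; its benzyl ester is chosen to block ring B because it leaves by hydrogenolysis and mild decarboxylation, whereas hot alkali would scramble methylene-bridged phloroglucinols by retro-Michael cleavage.

Step 1
Reactants: 1 4-methylresorcinol; 2 butanoyl chloride
Product: 3 1-(2,4-dihydroxy-5-methylphenyl)butan-1-one
Conditions: AlCl3 (3 equiv), PhNO2, 0 → 50 °C; then ice/aq. HCl
Reagents that add atoms: none
Why: Friedel–Crafts acylation (any aryl ester formed first should rearrange by Fries shift) should enter C6 of 1, the carbon para to one hydroxyl and ortho to the other and the less hindered of the two activated sites, as is general for 4-substituted resorcinols.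

Step 2
Reactants: 3 1-(2,4-dihydroxy-5-methylphenyl)butan-1-one
Product: 4 1-{3-[(dimethylamino)methyl]-2,4-dihydroxy-5-methylphenyl}butan-1-one
Conditions: Me2NH (40% aq.), HCHO (37% aq.), EtOH, 0 °C → rt
Reagents that add atoms: formaldehyde (C=O); dimethylamine (CNC)
Why: Phenolic Mannich reaction: C3 of 3, flanked by both hydroxyls, is the only activated ring carbon left (C5 carries the methyl, C6 is meta to both hydroxyls), so the iminium ion should enter there and the base should separate as its zwitterion.

Step 3
Reactants: 5 2,4,6-trihydroxybenzoic acid (monohydrate)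
Product: 6 benzyl 2,4,6-trihydroxybenzoate
Conditions: BnBr (1.0 equiv), KHCO3 (1.05 equiv), DMF, rt
Reagents that add atoms: benzyl bromide (BrCc1ccccc1)
Why: Carboxylate O-alkylation (SN2): one equivalent of bicarbonate deprotonates only the strongly acidic carboxyl group, so benzyl bromide should esterify it without touching the phenols or the ring, and room temperature avoids decarboxylation.

Step 4
Reactants: 4 1-{3-[(dimethylamino)methyl]-2,4-dihydroxy-5-methylphenyl}butan-1-one (2.1 equiv); 6 benzyl 2,4,6-trihydroxybenzoate
Product: 7 benzyl 3,5-bis[(3-butanoyl-2,6-dihydroxy-5-methylphenyl)methyl]-2,4,6-trihydroxybenzoate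
Conditions: 1,4-dioxane, 100 °C, N2 purge
Reagents that add atoms: none
Why: Thermal loss of dimethylamine from the acidic phenol 4 should give an ortho-quinone methide that is captured by the strongly nucleophilic free carbons C3 and C5 of 6 (Michael-type C-alkylation, the Mannich-base route to methylene-bridged phloroglucinols); the ester blocks the third ring carbon so that alkylation stops at the trimer, and neither partner has a ring position at which it could condense with itself.

Step 5
Reactants: 7 benzyl 3,5-bis[(3-butanoyl-2,6-dihydroxy-5-methylphenyl)methyl]-2,4,6-trihydroxybenzoate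
Product: 9 2,4-bis[(3-butanoyl-2,6-dihydroxy-5-methylphenyl)methyl]benzene-1,3,5-triol, via trimer carboxylic acid 8 (not isolated)
Conditions: H2 (1 atm), 10% Pd/C, EtOAc–MeOH, rt; filter; then dioxane–H2O, 70 °C
Reagents that add atoms: none
Why: Hydrogenolysis of the benzyl ester under neutral conditions should leave the chelated aryl ketones untouched, and the resulting 2,4,6-trihydroxybenzoic acid, made still more electron-rich by its two alkyl groups, should lose CO2 on gentle warming by ipso-protonation (protodecarboxylation), so that no alkali is needed.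

Step 6
Reactants: 9 2,4-bis[(3-butanoyl-2,6-dihydroxy-5-methylphenyl)methyl]benzene-1,3,5-triol
Product: 10 2,4-bis[(2,6-diacetoxy-3-butanoyl-5-methylphenyl)methyl]benzene-1,3,5-triyl triacetate (key-step precursor)
Conditions: Ac2O, pyridine, DMAP (cat.), rt → 40 °C
Reagents that add atoms: acetic anhydride (CC(=O)OC(C)=O)
Why: DMAP-catalysed acyl transfer should esterify all seven phenols, including the two hydrogen-bonded to the ketones, which removes the oxidisable free phenols and makes the three rings electron-poor for step 7.

Step 7
Reactants: 10 2,4-bis[(2,6-diacetoxy-3-butanoyl-5-methylphenyl)methyl]benzene-1,3,5-triyl triacetate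
Product: 12 2,4-bis[(2,6-diacetoxy-3-butanoyl-4-hydroxy-5-methylphenyl)methyl]benzene-1,3,5-triyl triacetate, via wing bis(trifluoroacetate) 11 (not isolated)
Conditions: [RuCl2(p-cymene)]2 (10 mol%), PhI(OCOCF3)2 (2.6 equiv), CF3CO2H–(CF3CO)2O–ClCH2CH2Cl, 80 °C; then aq. Na2S2O3; pH 7 phosphate buffer–THF, rt
Reagents that add atoms: [bis(trifluoroacetoxy)iodo]benzene, PhI(OCOCF3)2 (O=C(OI(OC(=O)C(F)(F)F)c1ccccc1)C(F)(F)F)
Why: Ru(OCOCF3)2(p-cymene) formed in situ (divalent ruthenium) should bind the butanoyl oxygen of a wing, cleave its only ortho C–H bond (C4' of the wing, between the ketone-bearing and the methyl-bearing carbon) by carboxylate-assisted concerted metalation–deprotonation to give a five-membered ruthenacycle, be oxidised by the trivalent iodine reagent to tetravalent ruthenium and release the aryl trifluoroacetate by C–O reductive elimination, the same cycle then running on the second wing. The closest known reaction type is the ruthenium- or palladium-catalysed ketone-directed ortho C–H hydroxylation of aryl alkyl ketones with PhI(OCOCF3)2 or persulfate in CF3CO2H/(CF3CO)2O. No ring is closed and no stereocentre is formed. Site selectivity is needed among three aromatic C–H bonds: only the two ortho to a ketone can reach a five-membered chelate, whereas the ring B hydrogen lies between two acetoxy groups whose ester carbonyls are poor donors and would need a six-membered metallacycle at a doubly flanked carbon. Chemoselectivity over the doubly benzylic CH2 bridges and the ketone α-CH2 groups is expected because the acetates make all three rings electron-poor, each bridge is shielded by four ortho acetoxy groups and no radical initiator is present. The anhydride should keep each new oxygen masked as its trifluoroacetate until the excess oxidant has been reduced, so that the para-alkylated phenol never meets trivalent iodine, and neutral aqueous hydrolysis should then free only the far more labile trifluoroacetates.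

Step 8
Reactants: 12 2,4-bis[(2,6-diacetoxy-3-butanoyl-4-hydroxy-5-methylphenyl)methyl]benzene-1,3,5-triyl triacetate
Product: 13 2,4-bis[(2,6-diacetoxy-3-butanoyl-4-methoxy-5-methylphenyl)methyl]benzene-1,3,5-triyl triacetate
Conditions: MeI (excess), Ag2O, CH2Cl2, 40 °C, dark
Reagents that add atoms: iodomethane (CI)
Why: Purdie-type O-methylation: Ag2O should activate only the two free, ketone-chelated phenols and precipitation of AgI drives the alkylation, while in the absence of carbonate or alkoxide the seven aryl acetates, none of which is adjacent to a new hydroxyl, should neither migrate nor be cleaved.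

Step 9
Reactants: 13 2,4-bis[(2,6-diacetoxy-3-butanoyl-4-methoxy-5-methylphenyl)methyl]benzene-1,3,5-triyl triacetate
Product: 14 2,4-bis[(3-butanoyl-2,6-dihydroxy-4-methoxy-5-methylphenyl)methyl]benzene-1,3,5-triol
Conditions: HCl (1.25 M in MeOH), THF, 40 °C, degassed
Reagents that add atoms: none
Why: Acid-catalysed transesterification with methanol should strip the seven activated aryl acetates as methyl acetate, while the aryl methyl ethers, the ketones and the diarylmethane bridges, which fragment under basic but not under mildly acidic conditions, stay intact.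

Step 10
Reactants: 15 (S)-2-methylbutanoic acid
Product: 16 (S)-2-methylbutanoyl chloride
Conditions: (COCl)2, DMF (cat.), CH2Cl2, 0 °C → rt; concentrate, use crude
Reagents that add atoms: oxalyl chloride (ClC(=O)C(=O)Cl)
Why: Acid chloride formation through the Vilsmeier-type chloroiminium species runs without base, so no ketene can form and the α-stereocentre of 15 should be retained.

Step 11
Reactants: 14 2,4-bis[(3-butanoyl-2,6-dihydroxy-4-methoxy-5-methylphenyl)methyl]benzene-1,3,5-triol; 16 (S)-2-methylbutanoyl chloride (1.1 equiv)
Product: 17 Agrimol B, (2S)-1-{3,5-bis[(3-butanoyl-2,6-dihydroxy-4-methoxy-5-methylphenyl)methyl]-2,4,6-trihydroxyphenyl}-2-methylbutan-1-one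
Conditions: AlCl3 (excess), PhNO2–CH2Cl2, 0 °C → rt; then ice/aq. HCl
Reagents that add atoms: none
Why: Friedel–Crafts C-acylation: the only unsubstituted aromatic carbon of 14 lies on the phloroglucinol ring B, the most nucleophilic ring, so the acylium ion from 16 should enter there; the (S)-stereocentre comes unchanged from 15 because acylium formation does not involve the α-hydrogen and the low temperature disfavours enolisation, and each wing carbonyl, already held in a six-membered chelate to aluminium through its ortho phenoxide, should not promote cleavage of its other ortho methoxy group.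

Compound list
1 | 4-methylresorcinol (4-methylbenzene-1,3-diol) | Cc1ccc(O)cc1O | starting material
2 | butanoyl chloride | CCCC(=O)Cl | starting material
3 | 1-(2,4-dihydroxy-5-methylphenyl)butan-1-one | CCCC(=O)c1cc(C)c(O)cc1O | intermediate
4 | 1-{3-[(dimethylamino)methyl]-2,4-dihydroxy-5-methylphenyl}butan-1-one | CCCC(=O)c1cc(C)c(O)c(CN(C)C)c1O | intermediate
5 | 2,4,6-trihydroxybenzoic acid | OC(=O)c1c(O)cc(O)cc1O | starting material
6 | benzyl 2,4,6-trihydroxybenzoate | O=C(OCc1ccccc1)c1c(O)cc(O)cc1O | intermediate
7 | benzyl 3,5-bis[(3-butanoyl-2,6-dihydroxy-5-methylphenyl)methyl]-2,4,6-trihydroxybenzoate | CCCC(=O)c1cc(C)c(O)c(Cc2c(O)c(Cc3c(O)c(C)cc(C(=O)CCC)c3O)c(O)c(C(=O)OCc4ccccc4)c2O)c1O | intermediate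
8 | 3,5-bis[(3-butanoyl-2,6-dihydroxy-5-methylphenyl)methyl]-2,4,6-trihydroxybenzoic acid (not isolated) | CCCC(=O)c1cc(C)c(O)c(Cc2c(O)c(Cc3c(O)c(C)cc(C(=O)CCC)c3O)c(O)c(C(=O)O)c2O)c1O | intermediate
9 | 2,4-bis[(3-butanoyl-2,6-dihydroxy-5-methylphenyl)methyl]benzene-1,3,5-triol | CCCC(=O)c1cc(C)c(O)c(Cc2c(O)cc(O)c(Cc3c(O)c(C)cc(C(=O)CCC)c3O)c2O)c1O | intermediate
10 | 2,4-bis[(2,6-diacetoxy-3-butanoyl-5-methylphenyl)methyl]benzene-1,3,5-triyl triacetate (trimer heptaacetate, key-step precursor) | CCCC(=O)c1c(OC(C)=O)c(Cc2c(OC(C)=O)cc(OC(C)=O)c(Cc3c(OC(C)=O)c(C)cc(C(=O)CCC)c3OC(C)=O)c2OC(C)=O)c(OC(C)=O)c(C)c1 | intermediate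
11 | heptaacetate carrying a trifluoroacetoxy group at C4' of each wing (not isolated) | CCCC(=O)c1c(OC(C)=O)c(Cc2c(OC(C)=O)cc(OC(C)=O)c(Cc3c(OC(C)=O)c(C)c(OC(=O)C(F)(F)F)c(C(=O)CCC)c3OC(C)=O)c2OC(C)=O)c(OC(C)=O)c(C)c1OC(=O)C(F)(F)F | intermediate
12 | 2,4-bis[(2,6-diacetoxy-3-butanoyl-4-hydroxy-5-methylphenyl)methyl]benzene-1,3,5-triyl triacetate (key-step product) | CCCC(=O)c1c(OC(C)=O)c(Cc2c(OC(C)=O)cc(OC(C)=O)c(Cc3c(OC(C)=O)c(C)c(O)c(C(=O)CCC)c3OC(C)=O)c2OC(C)=O)c(OC(C)=O)c(C)c1O | intermediate
13 | 2,4-bis[(2,6-diacetoxy-3-butanoyl-4-methoxy-5-methylphenyl)methyl]benzene-1,3,5-triyl triacetate | CCCC(=O)c1c(OC(C)=O)c(Cc2c(OC(C)=O)cc(OC(C)=O)c(Cc3c(OC(C)=O)c(C)c(OC)c(C(=O)CCC)c3OC(C)=O)c2OC(C)=O)c(OC(C)=O)c(C)c1OC | intermediate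
14 | 2,4-bis[(3-butanoyl-2,6-dihydroxy-4-methoxy-5-methylphenyl)methyl]benzene-1,3,5-triol | CCCC(=O)c1c(O)c(Cc2c(O)cc(O)c(Cc3c(O)c(C)c(OC)c(C(=O)CCC)c3O)c2O)c(O)c(C)c1OC | intermediate
15 | (S)-2-methylbutanoic acid | CC[C@H](C)C(=O)O | starting material
16 | (S)-2-methylbutanoyl chloride | CC[C@H](C)C(=O)Cl | intermediate
17 | Agrimol B, (2S)-1-{3,5-bis[(3-butanoyl-2,6-dihydroxy-4-methoxy-5-methylphenyl)methyl]-2,4,6-trihydroxyphenyl}-2-methylbutan-1-one | CCCC(=O)c1c(O)c(Cc2c(O)c(Cc3c(O)c(C)c(OC)c(C(=O)CCC)c3O)c(O)c(C(=O)[C@@H](C)CC)c2O)c(O)c(C)c1OC | target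

Total step count: 11 steps.
Longest linear sequence: 9 steps (steps 1, 2, 4, 5, 6, 7, 8, 9, 11).

Steps most likely to fail

Step 7. The twofold cyclometalation may stall after one wing at these crowded C–H bonds. The trivalent iodine oxidant may attack the CH2 bridges or the ketone α-positions, and acetates may be lost by acidolysis. The fallback separates C–H activation from oxidation. It sets out from 10, which would undergo ketone-directed ortho C–H borylation ([Ir(OMe)(cod)]2, AsPh3, B2pin2, octane, 120 °C) to give the bis(pinacolboronate) heptaacetate F1. Oxidation of the two C–B bonds with KHSO5 (as Oxone) in acetone–water at 0 °C, conditions that spare aryl acetates, should return to the route at 12.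

Step 11. The α-stereocentre may epimerise by Lewis-acid-promoted enolisation. Wing phenols may be O-acylated without transfer to carbon, the methyl ethers may be cleaved by AlCl3, and the bridges may break by retro-Friedel–Crafts reaction. The fallback is a Hoesch reaction, which needs neither AlCl3 nor an acylium ion. It sets out from 14, which would be treated with commercially offered (S)-2-methylbutanenitrile, ZnCl2 and HCl gas in Et2O–dioxane at 0 °C to precipitate the ring B ketiminium chloride F2. Hydrolysis of F2 in water at 60–70 °C should return to the route at 17.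

Step 4. Quinone methide release from 4 may be slow, the quinone methide may dimerise, or the reaction may stop after the first alkylation. The fallback inverts the polarity of the coupling. It sets out from 6, which would be bis-aminomethylated (Me2NH, HCHO, EtOH, rt) to the ring B bis-Mannich base F3. Its quinone methides form very readily and would be trapped at C3 of ketone 3 (excess, dioxane, 100 °C), returning to the route at 7.

Further compounds
F1 | step 7 | 2,4-bis{[2,6-diacetoxy-3-butanoyl-5-methyl-4-(4,4,5,5-tetramethyl-1,3,2-dioxaborolan-2-yl)phenyl]methyl}benzene-1,3,5-triyl triacetate | CCCC(=O)c1c(OC(C)=O)c(Cc2c(OC(C)=O)cc(OC(C)=O)c(Cc3c(OC(C)=O)c(C)c(B4OC(C)(C)C(C)(C)O4)c(C(=O)CCC)c3OC(C)=O)c2OC(C)=O)c(OC(C)=O)c(C)c1B5OC(C)(C)C(C)(C)O5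
F2 | step 11 | (2S)-1-{3,5-bis[(3-butanoyl-2,6-dihydroxy-4-methoxy-5-methylphenyl)methyl]-2,4,6-trihydroxyphenyl}-2-methylbutan-1-iminium chloride | CCCC(=O)c1c(O)c(Cc2c(O)c(Cc3c(O)c(C)c(OC)c(C(=O)CCC)c3O)c(O)c(C(=[NH2+])[C@@H](C)CC)c2O)c(O)c(C)c1OC.[Cl-]
F3 | step 4 | benzyl 3,5-bis[(dimethylamino)methyl]-2,4,6-trihydroxybenzoate | CN(C)Cc1c(O)c(CN(C)C)c(O)c(C(=O)OCc2ccccc2)c1O
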